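**Strategy.** Ring B is opened at C5–C6 and C8–C9 (labdane numbering, see remark). What remains is ring A as a cyclohexene ester in which the quaternary C10 holds the C9 acetate arm next to the enoate carbon C5, and a three-carbon C6–C7–C8 unit supplied as acryloyl(trimethyl)silane. In one flask the C9 enolate adds to the acylsilane (C8–C9), a Brook shift moves the charge to C6, C6 closes onto C5 (C5–C6), and the C4 enolate is alkylated. The step exploits the 1,3-placement of C5 and C9 around C10 and the tether it creates: the cis A/B fusion follows, and C4 becomes quaternary in the same flask.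

Key step: step 6

Remark: labdane numbering is used (C1–C10 decalin, C11/C12 chain, C13–C16 butenolide, C17 exocyclic CH2, C18/C19 the CH2OH carbons on C4, C20 the methyl on C10); the structure is read as written, i.e. as a cis-fused decalin with H5, C20, O3 and C11 on one face, called β below.

Step 1
Reactants: 1 propanal; 2 pyrrolidine; 3 allyl bromoacetate
Product: 5 allyl 3-methyl-4-oxobutanoate (racemic), via pyrrolidine enamine 4 (not isolated)
Conditions: pyrrolidine, K2CO3, Et2O, 0 °C; then 3, MeCN, 60 °C; then H2O/AcOH, rt
Reagents that add atoms: water, O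
Why: Stork enamine alkylation, in which the enamine of propanal is C-alkylated by the reactive α-bromo ester and then hydrolysed; the stereocentre formed is irrelevant because it becomes the enamine carbon of step 3.

Step 2
Reactants: 6 acrolein; 7 ethyl diazoacetate
Product: 8 ethyl 3-oxopent-4-enoate
Conditions: SnCl2 (10 mol%), CH2Cl2, rt
Reagents that add atoms: none
Why: Roskamp reaction, in which Lewis-acid-promoted addition of the diazo ester to the aldehyde, 1,2-hydride shift and loss of N2 should give the β-keto ester (Nazarov reagent), to be used crude.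

Step 3
Reactants: 5 allyl 3-methyl-4-oxobutanoate; 8 ethyl 3-oxopent-4-enoate
Product: 10 ethyl (S)-3-[2-(allyloxy)-2-oxoethyl]-3-methyl-6-oxocyclohex-1-ene-1-carboxylate, via Michael adduct 9 (not isolated)
Conditions: N-(4-dodecylphenylsulfonyl)pyrrolidine-2-carboxamide (20 mol%), ClCH2CH2Cl, rt; then piperidinium acetate (cat.), 40 °C
Reagents that add atoms: none
Why: amine-catalysed Robinson-type annulation, in which the enamine of the α-branched aldehyde adds to the vinyl ketone (Michael) and an intramolecular Knoevenagel condensation closes ring A; the chiral prolinamide (enantiomer chosen accordingly) shields one enamine face and should set C10 as S.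

Step 4
Reactants: 10 enone ester
Product: 11 ethyl (3S,6R)-3-[2-(allyloxy)-2-oxoethyl]-6-hydroxy-3-methylcyclohex-1-ene-1-carboxylate
Conditions: (S)-2-methyl-CBS-oxazaborolidine (20 mol%), catecholborane, toluene, −78 °C
Reagents that add atoms: none
Why: Corey–Bakshi–Shibata reduction, in which 1,2-hydride delivery under catalyst control (alkenyl as the large group) should give the (6R)-carbinol, i.e. the 3β-OH cis to the C10 methyl, independently of the remote C10 centre.

Step 5
Reactants: 12 methoxyallene
Product: 15 1-(trimethylsilyl)prop-2-en-1-one (acryloyltrimethylsilane), via silylallene 14 (not isolated)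
Conditions: n-BuLi, THF, −78 °C; Me3SiCl; then aq. oxalic acid, 0 °C
Reagents that add atoms: 13 chlorotrimethylsilane, C[Si](C)(C)Cl; water, O
Why: α-lithiation and C-silylation of the alkoxyallene followed by hydrolysis of the allenyl ether is the established preparation of α,β-unsaturated acylsilanes; 15 is used at once.

Step 6
Reactants: 11 allylic alcohol; 15 acryloyltrimethylsilane
Product: 18 cis-decalin β-keto allyl ester (C8 ketone; C9 CO2allyl; C4 CO2Et/CH2OSEM; 3β-OSEM; 5β-H; 10β-CH3), via silyl enol ether 17 (not isolated)
Conditions: LiN(i-Pr)2 (2.2 equiv), THF, −78 °C; 15, −78 to −30 °C; SEMCl (2.5 equiv), DMPU, −78 to 0 °C; aq. citric acid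
Reagents that add atoms: 16 2-(trimethylsilyl)ethoxymethyl chloride, C[Si](C)(C)CCOCCl
Why: Proposed new method: LiN(i-Pr)2 converts 11 into the alkoxide/ester-enolate dianion, the C9 enolate adds 1,2 to the acylsilane carbonyl (C8–C9), the resulting alkoxide undergoes [1,2]-Brook rearrangement to a siloxyallyl anion whose γ-carbon C6 adds to C5 of the ring A enoate (C5–C6), and the β-oxido ester enolate at C4 is C-alkylated by SEMCl while O3 is O-alkylated. The closest known reaction types are the Brook-rearrangement-mediated annulations of acryloylsilanes with ketone enolates and the γ-alkylation of siloxyallyl anions, here terminated by a Michael addition instead of a carbonyl addition. Ring B closes by 6-exo-trig conjugate addition. C5 is set by the tether: C6 can only reach the enoate face that carries C9, so H5 ends syn to the C10 methyl (cis ring fusion); C10 and C3 come from 11, while C9 and C4 are left unassigned because both are erased later (steps 8 and 12). The step needs 1,2- rather than 1,4-attack on the acylsilane and γ-attack of the allyl anion on C5 rather than five-membered acylation at the allyl ester carbonyl; the first is the usual course for lithium enolates at −78 °C, the second is favoured by the soft delocalised carbanion, the chair-like 6-exo geometry and the low temperature, and the free C3 alkoxide keeps the C4 enolate from β-elimination.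

Step 7
Reactants: 18 β-keto allyl ester
Product: 19 cis-decalin alcohol (C4 CH2OH/CH2OSEM; C8 ketone; C9 CO2allyl)
Conditions: NaH (1.1 equiv), THF, 0 °C; then LiAlH4, −20 to 0 °C
Reagents that add atoms: none
Why: enolate protection, in which the sodium enolate of the β-keto allyl ester is inert to hydride so that LiAlH4 should reduce only the ethyl ester at C4 to the hydroxymethyl group.

Step 8
Reactants: 19 β-keto allyl ester alcohol
Product: 20 9β-allyl ketone (C11 β, H9 α)
Conditions: Pd(PPh3)4 (5 mol%), THF, rt
Reagents that add atoms: none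
Why: Tsuji decarboxylative allylation, in which ionisation of the allyl ester, loss of CO2 and recombination of the regiodefined C8–C9 enolate with the π-allyl unit should deliver the allyl group to the convex β face (the face of H5 and CH3-20, away from ring A), setting C9.

Step 9
Reactants: 20 allyl ketone; 21 α-methylene-γ-butyrolactone
Product: 22 (E)-alkylidene lactone (C12=C13)
Conditions: second-generation Hoveyda–Grubbs catalyst (5 mol%), 21 (5 equiv), CH2Cl2, 40 °C
Reagents that add atoms: none
Why: olefin cross-metathesis of the terminal allyl group with the 1,1-disubstituted acrylate-type olefin should give the (E)-alkylidene lactone with loss of ethylene, the hindered ketone and the free alcohol being tolerated.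

Step 10
Reactants: 22 alkylidene lactone
Product: 23 butenolide ketone (C13=C14)
Conditions: RuHCl(CO)(PPh3)3 (5 mol%), toluene, 80 °C
Reagents that add atoms: none
Why: metal-hydride alkene isomerisation (hydrometalation/β-hydride elimination) should move the exocyclic conjugated double bond into the ring to the more stable butenolide; it is run while C8 is still a ketone so that no other alkene can migrate, and the neutral medium should leave C9 untouched.

Step 11
Reactants: 23 butenolide ketone
Product: 25 8(17)-methylene bis-SEM ether
Conditions: Zn, CH2Br2, TiCl4 (pre-formed Lombardo reagent), THF/CH2Cl2, 0 °C to rt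
Reagents that add atoms: 24 dibromomethane, BrCBr
Why: Takai–Lombardo methylenation, in which the non-basic titanium–zinc carbenoid should convert the hindered, enolisable C8 ketone into the exocyclic methylene without epimerising C9 and without attacking the lactone.

Step 12
Reactants: 25 bis-SEM ether
Product: 26 target
Conditions: MgBr2·OEt2 (excess), MeNO2/Et2O, rt
Reagents that add atoms: none
Why: Lewis-acid cleavage of both SEM ethers (bromide attack at silicon, loss of ethylene and formaldehyde) should free O3 and the second CH2OH without touching the exocyclic alkene or the butenolide; C4 then carries two identical CH2OH groups and is no longer a stereocentre.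

Compound list
1 | propanal | CCC=O | starting material
2 | pyrrolidine | C1CCNC1 | starting material
3 | allyl bromoacetate | BrCC(=O)OCC=C | starting material
4 | (E)-1-(prop-1-en-1-yl)pyrrolidine | C/C=C/N1CCCC1 | intermediate (not isolated)
5 | allyl 3-methyl-4-oxobutanoate (racemic) | O=CC(C)CC(=O)OCC=C | intermediate
6 | acrolein | C=CC=O | starting material
7 | ethyl diazoacetate | CCOC(=O)C=[N+]=[N-] | starting material
8 | ethyl 3-oxopent-4-enoate | C=CC(=O)CC(=O)OCC | intermediate
9 | 1-allyl 8-ethyl (S)-3-formyl-3-methyl-6-oxooctanedioate | O=C[C@](C)(CC(=O)OCC=C)CCC(=O)CC(=O)OCC | intermediate (not isolated)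
10 | ethyl (S)-3-[2-(allyloxy)-2-oxoethyl]-3-methyl-6-oxocyclohex-1-ene-1-carboxylate | C1=C(C(=O)OCC)C(=O)CC[C@@]1(C)CC(=O)OCC=C | intermediate
11 | ethyl (3S,6R)-3-[2-(allyloxy)-2-oxoethyl]-6-hydroxy-3-methylcyclohex-1-ene-1-carboxylate | C1=C(C(=O)OCC)[C@H](O)CC[C@@]1(C)CC(=O)OCC=C | intermediate
12 | methoxyallene (1-methoxypropa-1,2-diene) | COC=C=C | starting material
13 | chlorotrimethylsilane | C[Si](C)(C)Cl | starting material
14 | (1-methoxypropa-1,2-dien-1-yl)trimethylsilane | COC(=C=C)[Si](C)(C)C | intermediate (not isolated)
15 | 1-(trimethylsilyl)prop-2-en-1-one | C=CC(=O)[Si](C)(C)C | intermediate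
16 | 2-(trimethylsilyl)ethoxymethyl chloride (SEMCl) | C[Si](C)(C)CCOCCl | starting material
17 | C7=C8 trimethylsilyl enol ether of 18 (cis-decalin; C4 and C9 unassigned) | C[Si](C)(C)OC1=CC[C@H]2C(C(=O)OCC)(COCOCC[Si](C)(C)C)[C@H](OCOCC[Si](C)(C)C)CC[C@@]2(C)C1C(=O)OCC=C | intermediate (not isolated)
18 | cis-decalin β-keto allyl ester: C8 ketone, C9 CO2allyl, C4(CO2Et)(CH2OSEM), 3β-OSEM, 5β-H, 10β-CH3 (C4 and C9 unassigned) | O=C1CC[C@H]2C(C(=O)OCC)(COCOCC[Si](C)(C)C)[C@H](OCOCC[Si](C)(C)C)CC[C@@]2(C)C1C(=O)OCC=C | intermediate
19 | as 18 with C4(CH2OH)(CH2OSEM) | O=C1CC[C@H]2C(CO)(COCOCC[Si](C)(C)C)[C@H](OCOCC[Si](C)(C)C)CC[C@@]2(C)C1C(=O)OCC=C | intermediate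
20 | cis-decalin C8 ketone with 9β-allyl (H9 α), C4(CH2OH)(CH2OSEM), 3β-OSEM | O=C1CC[C@H]2C(CO)(COCOCC[Si](C)(C)C)[C@H](OCOCC[Si](C)(C)C)CC[C@@]2(C)[C@@H]1CC=C | intermediate
21 | α-methylene-γ-butyrolactone | C=C1CCOC1=O | starting material
22 | C8 ketone with (E)-C12=C13 alkylidene butyrolactone side chain | O=C1CC[C@H]2C(CO)(COCOCC[Si](C)(C)C)[C@H](OCOCC[Si](C)(C)C)CC[C@@]2(C)[C@@H]1C/C=C1\CCOC1=O | intermediate
23 | C8 ketone with the C13=C14 butenolide side chain | O=C1CC[C@H]2C(CO)(COCOCC[Si](C)(C)C)[C@H](OCOCC[Si](C)(C)C)CC[C@@]2(C)[C@@H]1CCC1=CCOC1=O | intermediate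
24 | dibromomethane | BrCBr | starting material
25 | 8(17)-methylene compound, 3-O-SEM and one CH2O-SEM | C=C1CC[C@H]2C(CO)(COCOCC[Si](C)(C)C)[C@H](OCOCC[Si](C)(C)C)CC[C@@]2(C)[C@@H]1CCC1=CCOC1=O | intermediate
26 | target (CNP0146463.1) | C=C1CC[C@H]2C(CO)(CO)[C@H](O)CC[C@@]2(C)[C@@H]1CCC1=CCOC1=O | target

Total step count: 12. Longest linear sequence: 10 steps (1, 3, 4, 6, 7, 8, 9, 10, 11, 12).

Steps most likely to fail

Step 6. The relay may break down because the siloxyallyl anion is protonated, acylates the allyl ester carbonyl in a five-membered closure, or the C3 alkoxide desilylates the acylsilane before the enolate adds. The fallback sets out from 11 and returns to the route at 18 with known reactions. Silylation (Me3SiCl, imidazole) gives the trimethylsilyl ether F1. Its lithium enolate (LiN(i-Pr)2, THF, −78 °C) is C-acylated with 3-bromopropanoyl chloride to the β-keto allyl ester bromide F2. Bu3SnH/AIBN (benzene, 80 °C) closes ring B by 6-exo-trig radical cyclisation onto the enoate, cis for the same tether reason, and acidic work-up removes the silyl ether to give the cis-fused hydroxy keto diester F3. The trianion of F3 (LiN(i-Pr)2, 3.2 equiv) is alkylated with SEMCl at C4 and O3 to give 18.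

Step 10. The double bond may fail to migrate into the lactone ring, or C9 may epimerise through the enol of the neighbouring ketone on prolonged heating. The fallback sets out from 22 and returns at 25. Stryker's reagent, [(Ph3P)CuH]6, reduces the conjugated alkylidene lactone chemoselectively to the saturated lactone F4. Lombardo methylenation (as in step 11) of the C8 ketone gives the methylene lactone F5. The lactone enolate (LiN(i-Pr)2, 2.2 equiv, −78 °C) is sulfenylated with PhSSPh to the α-phenylthio lactone F6. NaIO4 (MeOH/H2O) gives the sulfoxide F7, whose thermolysis (toluene, 110 °C) eliminates benzenesulfenic acid into the ring to give 25.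

Step 3. Facial selectivity in the enamine Michael addition of the α-branched aldehyde may be poor (low enantiomeric purity at C10), or the Nazarov reagent may polymerise under amine catalysis. The fallback sets out from 5 and 8 and returns at 11. The annulation is run without chiral control (pyrrolidine/AcOH, then piperidinium acetate) to give the racemic enone F8. The CBS reduction of step 4 then fixes the carbinol centre by catalyst control in both enantiomers, which turns them into 11 and its C10 epimer, the (3R,6R) diastereomer F9. These are separated by chromatography.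

Further compounds
F1 | step 6 | O-trimethylsilyl ether of 11 | C1=C(C(=O)OCC)[C@H](O[Si](C)(C)C)CC[C@@]1(C)CC(=O)OCC=C
F2 | step 6 | β-keto allyl ester bromide (C9 acylated, C9 unassigned) | C1=C(C(=O)OCC)[C@H](O[Si](C)(C)C)CC[C@@]1(C)C(C(=O)OCC=C)C(=O)CCBr
F3 | step 6 | cis-fused hydroxy keto diester (C4–H, free 3β-OH) | O=C1CC[C@H]2C(C(=O)OCC)[C@H](O)CC[C@@]2(C)C1C(=O)OCC=C
F4 | step 10 | C8 ketone with saturated α-alkyl-γ-butyrolactone side chain | O=C1CC[C@H]2C(CO)(COCOCC[Si](C)(C)C)[C@H](OCOCC[Si](C)(C)C)CC[C@@]2(C)[C@@H]1CCC1CCOC1=O
F5 | step 10 | 8(17)-methylene compound with saturated lactone | C=C1CC[C@H]2C(CO)(COCOCC[Si](C)(C)C)[C@H](OCOCC[Si](C)(C)C)CC[C@@]2(C)[C@@H]1CCC1CCOC1=O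
F6 | step 10 | α-phenylthio lactone | C=C1CC[C@H]2C(CO)(COCOCC[Si](C)(C)C)[C@H](OCOCC[Si](C)(C)C)CC[C@@]2(C)[C@@H]1CCC1(Sc3ccccc3)CCOC1=O
F7 | step 10 | α-phenylsulfinyl lactone | C=C1CC[C@H]2C(CO)(COCOCC[Si](C)(C)C)[C@H](OCOCC[Si](C)(C)C)CC[C@@]2(C)[C@@H]1CCC1(S(=O)c3ccccc3)CCOC1=O
F8 | step 3 | racemic enone (racemic 10) | C1=C(C(=O)OCC)C(=O)CCC1(C)CC(=O)OCC=C
F9 | step 3 | ethyl (3R,6R)-3-[2-(allyloxy)-2-oxoethyl]-6-hydroxy-3-methylcyclohex-1-ene-1-carboxylate | C1=C(C(=O)OCC)[C@H](O)CC[C@]1(C)CC(=O)OCC=C
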